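**Strategy.** Everything rests on a dearomative (3+2) annulation that builds the tetrahydrofuran ring onto the acylphloroglucinol core. Mirror-symmetric deoxycohumulone, which already carries both prenyl groups, is C-alkylated at a prenylated ring carbon by an (R)-configured epoxy tosylate, and the enol oxygen on the adjacent ring carbon then opens the epoxide. One operation thus forms the C-3–C-3a and O-1–C-2 bonds of the furan ring (benzofuran numbering of the target), the quaternary ring-fusion carbon C-3a, the C-2 stereocentre and the tertiary carbinol. It exploits the ambident enol unit C-3a/C-7a–O-1 of the six-membered ring, flanked by two equivalent prenylated carbons. Shi epoxidation of the remaining C-7 prenyl group finishes the target.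

Key step: step 4

Remark: the enolised β-triketone of the target and of the dearomatised intermediates is written in the tautomer of the given structure; the tautomers interconvert freely.

Step 1
Reactants: 1 phloroglucinol; 2 isobutyryl chloride
Product: 3 2-methyl-1-(2,4,6-trihydroxyphenyl)propan-1-one (phlorisobutyrophenone)
Conditions: AlCl3 (3 equiv), PhNO2, 65 °C; then ice/aq. HCl
Reagents that add atoms: none
Why: Friedel–Crafts C-acylation of the very electron-rich triol stops after one acyl group because the chelated aryl ketone deactivates the ring.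

Step 2
Reactants: 3 phlorisobutyrophenone; 4 prenyl bromide (2 equiv)
Product: 5 2-methyl-1-[2,4,6-trihydroxy-3,5-bis(3-methylbut-2-en-1-yl)phenyl]propan-1-one (deoxycohumulone)
Conditions: 10% aq. KOH, 0 °C
Reagents that add atoms: none
Why: Phenolate C-alkylation (SN2 of the ambident phloroglucinolate in water, where hydrogen bonding to oxygen favours attack through carbon) should place one prenyl group on each free ring carbon, and the dialkylated phenol is separated from mono- and trialkylated material.

Step 3
Reactants: 6 prenol (3-methylbut-2-en-1-ol)
Product: 8 [(2R)-3,3-dimethyloxiran-2-yl]methyl 4-methylbenzenesulfonate, via epoxy alcohol 7 (not isolated)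
Conditions: Ti(OiPr)4 (5 mol %), D-(−)-diisopropyl tartrate (7 mol %), tBuOOH (1.5 equiv), 4 Å MS, CH2Cl2, −20 °C; then P(OMe)3; then Et3N, DMAP (cat.), TsCl, −10 °C
Reagents that add atoms: tert-butyl hydroperoxide CC(C)(C)OO; p-toluenesulfonyl chloride Cc1ccc(cc1)S(Cl)(=O)=O
Why: Sharpless asymmetric epoxidation with the D-(−)-tartrate should deliver oxygen to the olefin face that gives the (R)-epoxy alcohol 7, which is tosylated in situ so that the volatile, water-soluble epoxy alcohol need not be isolated.

Step 4
Reactants: 5 deoxycohumulone; 8 [(2R)-3,3-dimethyloxiran-2-yl]methyl 4-methylbenzenesulfonate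
Product: 10 (2S,3aR)-4-hydroxy-2-(2-hydroxypropan-2-yl)-3a,7-bis(3-methylbut-2-en-1-yl)-5-(2-methylpropanoyl)-3,3a-dihydro-1-benzofuran-6(2H)-one, via C-alkylated epoxide 9 (not isolated)
Conditions: LiN(SiMe3)2 (2.0 equiv), toluene–THF (5:1), −20 → 25 °C; then LiN(SiMe3)2 (1.0 equiv), 45 °C; then 0.5 M aq. HCl, 0 °C
Reagents that add atoms: none
Why: Proposed new method: the dilithium phenolate of 5, a contact ion pair in toluene that favours carbon over oxygen attack, displaces the tosylate of 8 by SN2 at one prenylated ring carbon to give the dearomatised epoxide 9, and the third equivalent of base turns 9 into its dianion, whose enolate oxygen on the neighbouring ring carbon opens the epoxide at its CH carbon. The closest known reaction types are the alkylative dearomatisation of acylphloroglucinols with allylic halides, the base-induced cyclisation of epoxidised prenyl groups onto neighbouring enol oxygens and the tandem C-alkylation/O-cyclisation of 1,3-dicarbonyl compounds with epihalohydrins. The furan ring closes 5-exo-tet at the secondary epoxide carbon, which under basic conditions is preferred over 6-endo attack at the tertiary carbon. C-2 (S) follows from stereospecific inversion at the (R)-epoxide carbon of 8; C-3a (R) is set in the C-alkylation, where the lithium on the unchelated phenolate oxygen between the two prenylated carbons is expected to bind the epoxide oxygen, and the transition state that turns the CMe2 group away from the ring then delivers the (R)-electrophile to the face that leads to the 2,3a-trans product, any cis epimer being removed by chromatography. The step needs site, C/O and O/O selectivity: the mirror symmetry of 5 makes the two prenylated carbons equivalent, the lithium contact ion pair secures C-alkylation, and closure goes through the oxygen between the two alkylated carbons because the other neighbouring oxygen is tied up in the chelate of the acyl group.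

Step 5
Reactants: 10 bicyclic diprenyl alcohol
Product: 11 (2S,3aR)-7-{[(2R)-3,3-dimethyloxiran-2-yl]methyl}-4-hydroxy-2-(2-hydroxypropan-2-yl)-3a-(3-methylbut-2-en-1-yl)-5-(2-methylpropanoyl)-3,3a-dihydro-1-benzofuran-6(2H)-one (CNP0395488.1)
Conditions: D-fructose-derived Shi ketone (0.3 equiv), Oxone (2KHSO5·KHSO4·K2SO4), K2CO3, Bu4NHSO4 (cat.), MeCN–CH2(OMe)2–aq. Na2B4O7 buffer, −10 °C, stopped at partial conversion, cold quench to pH 7
Reagents that add atoms: potassium peroxymonosulfate [K+].[O-]S(=O)(=O)OO
Why: Shi epoxidation through the spiro transition state of the chiral dioxirane should give the (R)-epoxide of a trisubstituted olefin under catalyst control, it is expected to prefer the C-7 prenyl group on the planar enone edge over the neopentyl-type prenyl group on the congested quaternary C-3a, and the weakly nucleophilic mono-anionic triketonate should leave the new epoxide intact at low temperature.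

**Compound list**

1 | phloroglucinol (benzene-1,3,5-triol) | Oc1cc(O)cc(O)c1 | starting material
2 | isobutyryl chloride (2-methylpropanoyl chloride) | CC(C)C(Cl)=O | starting material
3 | 2-methyl-1-(2,4,6-trihydroxyphenyl)propan-1-one (phlorisobutyrophenone) | CC(C)C(=O)c1c(O)cc(O)cc1O | intermediate
4 | prenyl bromide (1-bromo-3-methylbut-2-ene) | CC(C)=CCBr | starting material
5 | 2-methyl-1-[2,4,6-trihydroxy-3,5-bis(3-methylbut-2-en-1-yl)phenyl]propan-1-one (deoxycohumulone) | CC(C)=CCc1c(O)c(CC=C(C)C)c(O)c(C(=O)C(C)C)c1O | intermediate
6 | prenol (3-methylbut-2-en-1-ol) | CC(C)=CCO | starting material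
7 | [(2R)-3,3-dimethyloxiran-2-yl]methanol | OC[C@H]1OC1(C)C | intermediate
8 | [(2R)-3,3-dimethyloxiran-2-yl]methyl 4-methylbenzenesulfonate | Cc1ccc(cc1)S(=O)(=O)OC[C@H]1OC1(C)C | intermediate
9 | 4-{[(2R)-3,3-dimethyloxiran-2-yl]methyl}-3,5-dihydroxy-4,6-bis(3-methylbut-2-en-1-yl)-2-(2-methylpropanoyl)cyclohexa-2,5-dien-1-one, quaternary carbon configured as in 10 | CC(C)=CC[C@]1(C[C@H]2OC2(C)C)C(O)=C(CC=C(C)C)C(=O)C(C(=O)C(C)C)=C1O | intermediate
10 | (2S,3aR)-4-hydroxy-2-(2-hydroxypropan-2-yl)-3a,7-bis(3-methylbut-2-en-1-yl)-5-(2-methylpropanoyl)-3,3a-dihydro-1-benzofuran-6(2H)-one | CC(C)=CC[C@]12C[C@@H](C(C)(C)O)OC1=C(CC=C(C)C)C(=O)C(C(=O)C(C)C)=C2O | intermediate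
11 | (2S,3aR)-7-{[(2R)-3,3-dimethyloxiran-2-yl]methyl}-4-hydroxy-2-(2-hydroxypropan-2-yl)-3a-(3-methylbut-2-en-1-yl)-5-(2-methylpropanoyl)-3,3a-dihydro-1-benzofuran-6(2H)-one | CC(C)=CC[C@]12C[C@@H](C(C)(C)O)OC1=C(C[C@H]1OC1(C)C)C(=O)C(C(=O)C(C)C)=C2O | target

**Step count.** Total: 5 steps. Longest linear sequence: 4 steps (steps 1, 2, 4, 5); step 3 is the convergent branch.

**Steps most likely to fail**

1. Step 4 (proposed new method). The C-alkylation may show poor facial selectivity at the new quaternary carbon, since the chelated transition state is only a model, and O-alkylation by the sulfonate may compete with attack through the hindered ring carbon. The fallback uses known chemistry; it sets out from compound 5 and comes back to the route at compound 10, and it fixes C-2 on the aromatic ring first and creates the quaternary carbon afterwards under substrate control. Compound 5 is peracetylated (Ac2O, pyridine, DMAP) to give deoxycohumulone triacetate F1, which shields the oxidation-prone phenol. Shi epoxidation of F1 with the D-fructose-derived ketone, stopped at partial conversion, should give the (R)-mono-epoxide triacetate F2. K2CO3 in MeOH removes the acetates, and the phenolate para to the acyl group then opens the epoxide 5-exo with inversion to give the (2S)-7-prenyl dihydrobenzofuran F3. Alkylative dearomatisation of F3 by 4 (aq. KOH, 0 °C) at the ring-fusion carbon, on the face anti to the C-2 carbinol substituent, gives compound 10 after separation from material alkylated at C-7.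

2. Step 5. The dioxirane may discriminate poorly between the two prenyl olefins, so that the C-3a prenyl group or both are epoxidised. Long exposure to the basic buffer may also let the C-6 enolate oxygen open the new epoxide, which is why the reaction is run cold and quenched early. The fallback sets out from compound 3 and comes back to the route at compound 11; it carries the substituent of the quaternary carbon as an allyl placeholder that the dioxirane leaves alone. Compound 3 is C-allylated by allyl bromide (aq. KOH, 0 °C) to give 3-allylphlorisobutyrophenone F4, which is C-prenylated by 4 to give the 3-allyl-5-prenyl phenol F5. Annulation of F5 by 8 under the conditions of the key annulation gives, after separation from the regioisomer alkylated at the prenylated carbon, the 3a-allyl-7-prenyl bicyclic alcohol F6. Shi epoxidation of F6, which holds a single trisubstituted olefin, gives the 3a-allyl epoxide F7. Cross-metathesis of F7 and 2-methylbut-2-ene (second-generation Grubbs catalyst, CH2Cl2, 40 °C) turns the allyl group into the prenyl group and gives compound 11.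

3. Step 2. Over-alkylation to triprenylated dearomatised material and O-alkylation may consume much of the phenol before the dialkylated stage is reached cleanly. The fallback sets out from compound 3 and comes back to the route at compound 5; it replaces phenolate alkylation by an acid-mediated Friedel–Crafts prenylation using 2-methylbut-3-en-2-ol and BF3·OEt2 in dioxane at room temperature, which proceeds through the tertiary allyl cation and avoids SN2 O-alkylation; no new compound is made, entry F0.

**Further compounds**

F1 | step 4 | 2-(2-methylpropanoyl)-4,6-bis(3-methylbut-2-en-1-yl)benzene-1,3,5-triyl triacetate (deoxycohumulone triacetate) | CC(C)=CCc1c(OC(C)=O)c(CC=C(C)C)c(OC(C)=O)c(C(=O)C(C)C)c1OC(C)=O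
F2 | step 4 | 4-{[(2R)-3,3-dimethyloxiran-2-yl]methyl}-2-(2-methylpropanoyl)-6-(3-methylbut-2-en-1-yl)benzene-1,3,5-triyl triacetate | CC(C)=CCc1c(OC(C)=O)c(C[C@H]2OC2(C)C)c(OC(C)=O)c(C(=O)C(C)C)c1OC(C)=O
F3 | step 4 | 1-[(2S)-4,6-dihydroxy-2-(2-hydroxypropan-2-yl)-7-(3-methylbut-2-en-1-yl)-2,3-dihydro-1-benzofuran-5-yl]-2-methylpropan-1-one | CC(C)(O)[C@@H]1Cc2c(O1)c(CC=C(C)C)c(O)c(C(=O)C(C)C)c2O
F4 | step 5 | 2-methyl-1-[2,4,6-trihydroxy-3-(prop-2-en-1-yl)phenyl]propan-1-one (3-allylphlorisobutyrophenone) | C=CCc1c(O)cc(O)c(C(=O)C(C)C)c1O
F5 | step 5 | 2-methyl-1-[2,4,6-trihydroxy-3-(3-methylbut-2-en-1-yl)-5-(prop-2-en-1-yl)phenyl]propan-1-one | C=CCc1c(O)c(CC=C(C)C)c(O)c(C(=O)C(C)C)c1O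
F6 | step 5 | (2S,3aR)-4-hydroxy-2-(2-hydroxypropan-2-yl)-7-(3-methylbut-2-en-1-yl)-5-(2-methylpropanoyl)-3a-(prop-2-en-1-yl)-3,3a-dihydro-1-benzofuran-6(2H)-one | C=CC[C@]12C[C@@H](C(C)(C)O)OC1=C(CC=C(C)C)C(=O)C(C(=O)C(C)C)=C2O
F7 | step 5 | (2S,3aR)-7-{[(2R)-3,3-dimethyloxiran-2-yl]methyl}-4-hydroxy-2-(2-hydroxypropan-2-yl)-5-(2-methylpropanoyl)-3a-(prop-2-en-1-yl)-3,3a-dihydro-1-benzofuran-6(2H)-one | C=CC[C@]12C[C@@H](C(C)(C)O)OC1=C(C[C@H]1OC1(C)C)C(=O)C(C(=O)C(C)C)=C2O
F0 | step 2 | none | none
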